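## Structural features

The target 24 is a 2,3,4-trisubstituted tetrahydrofuran (ring atoms O1, C7', C8', C8, C9). C7' carries the catechol ring, C8' the C9' hydroxymethyl group, and C8 an exocyclic secondary benzylic carbinol C7 bonded to the guaiacyl ring. Four contiguous stereocentres, C7 (R), C8 (R), C8' (R) and C7' (S), stand in a row; on the ring the C7' aryl is trans to the C9' arm, which is cis to the C7 arm, and C7 lies outside the ring. The fragile groups are the free catechol and guaiacol (oxidation, especially in base) and the two benzylic C–O bonds, C7–OH and C7'–O1, which ionise in acid and can be hydrogenolysed. The real difficulty is the crowded 3,4-cis relation next to a 2,3-trans aryl, together with a C7 configuration that ring-based control cannot reach. The key step uses the fact that C8 sits between C7 and C9 and can be made a trigonal radical by loss of a carboxyl group, so its earlier configuration is irrelevant; closure of C8 onto C8' of an alkenylboronate hung on the (S)-C7' ether oxygen builds the ring, and the boron on C9' is both the radical-stabilising group and a masked hydroxyl. Two design points follow from these sensitivities. Boron is introduced only after the peroxide-mediated auxiliary cleavage, because a C–B bond does not survive hydroperoxide. The oxa-Michael adduct is made as a methyl ester, because acidolysis of a tert-butyl ester would ionise the electron-rich propargylic benzylic ether.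

## Logic of the disconnections

24 to 23: the three aryl O–CH2Ph bonds are cut. The phenols stay masked by groups that come off without acid or base. The forward hydrogenolysis must spare the benzylic C7–OH and C7'–O1 bonds.

23 to 22: the O–Si bond at C7 is cut. The silyl ether keeps the C7 oxygen inert through activation and radical chemistry. Fluoride must leave everything else untouched.

22 to 21: the C9'–O bond is traced to a C9'–B bond. Boron is a hydroxyl surrogate that also activates the alkene of the preceding step. The oxidation must be mild enough for electron-rich arenes and the silyl ether.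

21 to 20: the C8–C8' ring bond is cut, opening the tetrahydrofuran. This removes the ring and two stereocentres and leaves an acyclic chain in which only C7 and C7' matter, C8 becoming a carboxyl-bearing carbon. The forward step needs 5-exo closure faster than hydrogen transfer and a chair that places the C7' aryl and the C7 arm pseudo-equatorial.

20 to 18 and 19: the C9'–B and C8'–H bonds across the alkyne are cut. Boron arrives late, after all peroxide chemistry. The forward hydroboration must be terminal, syn, and tolerant of the N-acyloxyphthalimide.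

18 to 17: the acyl O–N bond is cut. The radical precursor comes from a plain acid. The coupling must not cause β-elimination at C8.

17 to 15 (through 16): the acyl–N bond to the auxiliary is cut. Cleavage must be exocyclic and is done while the molecule carries an alkyne and no boron.

15 to 14: the O–Si bond at C7 is cut. Silylation blocks retro-aldol and β-lactone formation in later steps.

14 to 10 and 11 (through 12 and 13): the C7–C8 bond is cut. This aldol creates the C7 carbinol under reagent control; the C8 outcome is immaterial. The enolate must form without loss of the β-alkoxy group, and 8 must dictate the aldehyde face.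

10 to 7 and 8 (through 9): the acyl–N bond is cut, attaching the controller to a simple acid.

7 to 6: the ester O–CH3 bond is cut. Basic hydrolysis avoids acid near the C7' ether.

6 to 4 and 5: the C9–O bond is cut. Conjugate addition gives the three-carbon acid chain in one step. The conditions must not isomerise the propargylic ether.

4 to 1 and 2 (through 3): the C7'–C(sp) bond is cut. This sets C7' and supplies the two carbons that become C8' and C9'. The forward step needs enantioface control at the aldehyde.

## Other disconnections considered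

Alternative 1: The cut removes O1–C7' and C8–C8' together, leading back to racemic 2-vinyloxirane A1 and the arylidene malonate A2 (the Knoevenagel product of 1). In the forward key step zerovalent palladium, from Pd2(dba)3 and a chiral diphosphine, would ionise A1 to a π-allylpalladium alkoxide. The alkoxide adds to A2 and the malonate carbon closes on the allyl terminus, giving the 2,4-trans diester A3.
- In favour: enantiocontrol is catalytic, a racemic commodity epoxide is used, no auxiliary is needed, and the ring stands two steps from 1. After removal of one ester, the remaining C8' substituent is epimerisable and should prefer to lie trans to the C7' aryl, hence cis to the C8 substituent. That thermodynamic handle on the 3,4-cis relation is better than the kinetic preference the chosen plan relies on.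
- Against: the dialkoxyaryl group makes A2 a weak acceptor for a reversible alkoxide addition. C8' is born quaternary, so dealkoxycarbonylation, reduction and protection steps follow. C7 must be made by cleaving the vinyl group and adding a guaiacyl organometallic to an epimerisable α-branched aldehyde with no dependable facial bias.
- Comparison: on structure the alternative is the better at C8' and in being catalytic, and the chosen plan is clearly the better at C7, which it fixes by an auxiliary before the ring exists. On mechanism the polar palladium step depends on the electrophilicity of A2, whereas the radical closure is indifferent to the electron-rich arenes. On step economy the two are about equal once the adjustments after A3 are counted.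

Alternative 2: After retro-reduction and retro-Baeyer–Villiger, the cut removes C7–C8 and C8'–C9', leading to the (S)-2-aryl-2,5-dihydrofuran A4 and the arylketene A5. In the forward key step A5, generated in the flask, would add suprafacially across C8=C8' of A4 on the face away from the C7' aryl to give the cyclobutanone A6. Baeyer–Villiger insertion between C9' and C7 with retention would give the lactone A7, and hydride reduction of A7 would give 23 directly. On numbering: with the ketone as C6 of the bicycle, the tetrahydrofuran aryl sits on C4 (4-exo). A 2-aryl locant would describe the other orientation, with the carbonyl on C8, which leads to the wrong constitution.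
- In favour: three stereocentres, C7 included, are set in one step. The cis ring fusion makes the 3,4-cis relation certain, which is better than the chosen plan. A4 is about three steps from 4 (semi-hydrogenation, O-allylation, ring-closing metathesis), so 23 would be reached in fewer steps than in the chosen plan.
- Against: aryl(hydrido)ketenes dimerise and add sluggishly to unactivated 1,2-disubstituted alkenes. C8 and C8' of A4 are electronically almost alike, so the required orientation is not secured. The endo aryl needed for 7R is the normal thermal outcome, but Lewis-acid activation, the usual cure for low reactivity, tends to erode it.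
- Comparison: the alternative is the better on step count and on certainty of ring fusion. The two are equal on the source of absolute configuration, since both take C7' from the same alkynol. The alternative is the weaker on regiochemistry and reactivity, because in the chosen plan the tether decides which carbons bond.

Alternative 3: The cut removes C9–C8 and C7'–C8', leading to the α-chloro ether A8 and the menthyloxybutenolide A9. In the forward key step CsF would strip silicon from A8 with loss of chloride; the aryl-substituted carbonyl ylide would then add across the butenolide double bond of A9 anti to the menthyloxy group, giving A10. On numbering: in A10 the aryl carbon is bonded to the bridgehead that carries the lactone carbonyl, so it is C8 of the bicycle (8-exo); a 6-aryl locant would be the opposite orientation. The menthyl group required is (1S,2R,5S), from (+)-menthol.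
- In favour: both ring C–C bonds and three ring stereocentres are set in one step. Absolute control comes from a crystalline acetal. The cis fusion again guarantees 3,4-cis, which is better than the chosen plan. C9' arrives at a convenient oxidation level, and the sequence is potentially the shortest of the four.
- Against: A8 with an electron-rich aryl is an extremely ionisable α-chloro ether. Neither the orientation of an unsymmetrical non-stabilised ylide nor the exo placement of the aryl is secured. The less available menthol antipode is needed. C7 arrives as an acetal carbon without its aryl, so it must be unmasked and arylated with uncertain facial control.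
- Comparison: the alternative is the better on step count and ring fusion. The chosen plan is the better on C7 and on regiochemical certainty. Mechanistically both key steps are kinetically controlled additions to an alkene, but the radical closure is intramolecular and therefore has no orientation problem.

Key step: step 10

Assumption (remark on the chemistry): the ProPhenol antipode in step 1 is the one that directs alkynyl transfer to the Si face of 1; both antipodes are commercial, so the required configuration is accessible whichever antipode that is.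

## Route

Step 1
Reactants: 1 3,4-bis(benzyloxy)benzaldehyde; 2 ethynyltrimethylsilane
Product: 4 (S)-1-[3,4-bis(benzyloxy)phenyl]prop-2-yn-1-ol, via silylated alkynol 3 (not isolated)
Conditions: 2 (3 equiv), Me2Zn (3 equiv), ProPhenol (10 mol%), Ph3PO (20 mol%), toluene, 0 °C → rt; aqueous NH4Cl work-up; then K2CO3 (cat.), MeOH, rt
Reagents that add atoms: none
Why: Zinc–ProPhenol catalysed enantioselective alkynylation of an aryl aldehyde; the dinuclear zinc complex holds aldehyde and alkynylzinc together and delivers the alkynyl group to the Si face, setting C7' (R descriptor in 3, S in 4, same geometry). Methanolysis of the C(sp)–Si bond is standard and leaves the carbinol untouched.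

Step 2
Reactants: 4 (S)-alkynol; 5 methyl acrylate
Product: 6 methyl 3-{[(1S)-1-[3,4-bis(benzyloxy)phenyl]prop-2-yn-1-yl]oxy}propanoate
Conditions: 5 (3 equiv), PMe3 (10 mol%), THF, 0 °C → rt
Reagents that add atoms: none
Why: Phosphine-catalysed oxa-Michael addition; the phosphonium enolate formed from PMe3 and the acrylate deprotonates the alcohol and the alkoxide adds to a second acrylate. No free strong base is present, so the acidic propargylic C7'–H should not isomerise to an allene, and the stereocentre is not touched.

Step 3
Reactants: 6 methyl ester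
Product: 7 3-{[(1S)-1-[3,4-bis(benzyloxy)phenyl]prop-2-yn-1-yl]oxy}propanoic acid
Conditions: LiOH·H2O (2 equiv), THF/H2O 3:1, 0 °C → rt; 1 M HCl to pH 3 at 0 °C
Reagents that add atoms: lithium hydroxide, [Li+].[OH-]
Why: Ester saponification; once the carboxylate forms, retro-Michael loss of the alkoxide is disfavoured. Base is used instead of tert-butyl ester acidolysis to protect the ionisable C7' ether.

Step 4
Reactants: 7 acid; 8 (R)-4-benzyloxazolidin-2-one
Product: 10 (4R)-4-benzyl-3-(3-{[(1S)-1-[3,4-bis(benzyloxy)phenyl]prop-2-yn-1-yl]oxy}propanoyl)oxazolidin-2-one, via pivalic mixed anhydride 9 (not isolated)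
Conditions: PivCl (1.1 equiv), Et3N (2.5 equiv), THF, −20 °C; then LiCl (1.1 equiv), 8 (1.05 equiv), −20 °C → rt
Reagents that add atoms: none
Why: Mixed-anhydride N-acylation of an oxazolidinone promoted by LiCl; the oxazolidinone attacks the unhindered carbonyl of 9, not the pivaloyl carbonyl.

Step 5
Reactants: 10 imide; 11 4-(benzyloxy)-3-methoxybenzaldehyde
Product: 14 (4R)-4-benzyl-3-[(2R,3R)-3-[4-(benzyloxy)-3-methoxyphenyl]-2-({[(1S)-1-[3,4-bis(benzyloxy)phenyl]prop-2-yn-1-yl]oxy}methyl)-3-hydroxypropanoyl]oxazolidin-2-one, via boron Z-enolate 12 (not isolated), via boron aldolate 13 (not isolated)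
Conditions: Bu2BOTf (1.2 equiv), i-Pr2NEt (1.4 equiv), CH2Cl2, −78 → 0 °C; 11 (1.2 equiv), −78 → 0 °C; pH 7 buffer, MeOH, 30% H2O2, 0 °C
Reagents that add atoms: none
Why: Evans syn aldol; the Z boron enolate reacts through a closed chair with the auxiliary carbonyl turned away, and the aldehyde is attacked on the face remote from the benzyl group of the (R)-auxiliary, which sets C7 as R (and C8 as R, later erased). Boron enolates of β-alkoxy imides do not readily expel alkoxide, and any adduct from the minor C7' enantiomer becomes a separable diastereomer here.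

Step 6
Reactants: 14 syn-aldol imide
Product: 15 (4R)-4-benzyl-3-[(2R,3R)-3-[4-(benzyloxy)-3-methoxyphenyl]-2-({[(1S)-1-[3,4-bis(benzyloxy)phenyl]prop-2-yn-1-yl]oxy}methyl)-3-[(tert-butyldimethylsilyl)oxy]propanoyl]oxazolidin-2-one
Conditions: TBSOTf (1.3 equiv), 2,6-lutidine (2 equiv), CH2Cl2, −78 → 0 °C
Reagents that add atoms: tert-butyldimethylsilyl trifluoromethanesulfonate, CC(C)(C)[Si](C)(C)OS(=O)(=O)C(F)(F)F
Why: Silylation of a hindered secondary alcohol with a silyl triflate under buffered conditions; it blocks retro-aldol and later β-lactone formation from the active ester.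

Step 7
Reactants: 15 silylated imide
Product: 17 (2R,3R)-3-[4-(benzyloxy)-3-methoxyphenyl]-2-({[(1S)-1-[3,4-bis(benzyloxy)phenyl]prop-2-yn-1-yl]oxy}methyl)-3-[(tert-butyldimethylsilyl)oxy]propanoic acid, via peroxy acid 16 (not isolated)
Conditions: LiOH·H2O (2 equiv), 30% H2O2 (4 equiv), THF/H2O 3:1, 0 °C; aqueous Na2SO3; 1 M HCl to pH 3 at 0 °C
Reagents that add atoms: hydrogen peroxide, OO
Why: Hydroperoxide cleavage of an N-acyloxazolidinone; the small, highly nucleophilic hydroperoxide attacks the exocyclic carbonyl even of a hindered acyl group and sulfite reduces the percarboxylate. It is run while the molecule carries an alkyne and no boron, and any epimerisation at C8 is harmless.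

Step 8
Reactants: 17 acid
Product: 18 1,3-dioxoisoindolin-2-yl (2R,3R)-3-[4-(benzyloxy)-3-methoxyphenyl]-2-({[(1S)-1-[3,4-bis(benzyloxy)phenyl]prop-2-yn-1-yl]oxy}methyl)-3-[(tert-butyldimethylsilyl)oxy]propanoate
Conditions: N-hydroxyphthalimide (1.1 equiv), DIC (1.1 equiv), DMAP (5 mol%), CH2Cl2, 0 °C → rt
Reagents that add atoms: N-hydroxyphthalimide, O=C1c2ccccc2C(=O)N1O
Why: Carbodiimide esterification to the redox-active ester; near-neutral conditions and only catalytic DMAP keep β-elimination at C8 unlikely.

Step 9
Reactants: 18 alkynyl redox-active ester; 19 pinacolborane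
Product: 20 1,3-dioxoisoindolin-2-yl (2R,3R)-3-[4-(benzyloxy)-3-methoxyphenyl]-2-({[(1S,2E)-1-[3,4-bis(benzyloxy)phenyl]-3-(4,4,5,5-tetramethyl-1,3,2-dioxaborolan-2-yl)prop-2-en-1-yl]oxy}methyl)-3-[(tert-butyldimethylsilyl)oxy]propanoate
Conditions: 19 (1.5 equiv), Cy2BH (10 mol%), THF, 0 °C → rt
Reagents that add atoms: none
Why: Dialkylborane-catalysed hydroboration of a terminal alkyne; Cy2BH adds syn and anti-Markovnikov, and exchange with pinacolborane releases the E alkenylboronate and regenerates the catalyst. Pinacolborane itself does not reduce esters or imides, and the step sits after all peroxide chemistry.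

Step 10
Reactants: 20 alkenylboronate redox-active ester
Product: 21 (2S,3S,4R)-2-[3,4-bis(benzyloxy)phenyl]-4-{(R)-[4-(benzyloxy)-3-methoxyphenyl][(tert-butyldimethylsilyl)oxy]methyl}-3-[(4,4,5,5-tetramethyl-1,3,2-dioxaborolan-2-yl)methyl]tetrahydrofuran
Conditions: Ru(bpy)3Cl2·6H2O (2 mol%), Hantzsch ester (1.5 equiv), degassed MeCN/CH2Cl2 1:1 (0.02 M), 450 nm LEDs, rt
Reagents that add atoms: none
Why: Decarboxylative radical cyclisation of a redox-active ester, the intramolecular form of the known photoreductive Giese-type addition of N-acyloxyphthalimide-derived radicals to vinyl boronic esters. Photoexcited Ru(bpy)3Cl2 is reduced by the Hantzsch ester to the monovalent ruthenium complex, which passes one electron to the phthalimide; N–O cleavage and loss of CO2 leave a trigonal secondary radical at C8, so both C8 epimers of 20 give the same intermediate. The tetrahydrofuran closes 5-exo-trig: C8 attacks the alkene carbon next to C7' (the future C8'), favoured by ring size and because the new C9' radical is stabilised by the empty boron p orbital. C8' is set trans to the C7' aryl because that aryl is pseudo-equatorial in the chair-like transition state, and C8 is set cis to the C9' arm because the C7 silyloxybenzyl group on the radical carbon takes the pseudo-equatorial site of the same chair. The C9' radical is then quenched by hydrogen-atom transfer from the Hantzsch ester, giving the CH2–B unit. The step needs cyclisation ahead of premature hydrogen transfer (fast oxygen-tethered 5-exo closure, high dilution, a weak hydrogen donor), electron transfer to the phthalimide only, and no β-elimination of the active ester (no amine base is added). C7 and C7' are spectators and keep their configurations.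

Step 11
Reactants: 21 cyclised boronate
Product: 22 [(2S,3R,4R)-2-[3,4-bis(benzyloxy)phenyl]-4-{(R)-[4-(benzyloxy)-3-methoxyphenyl][(tert-butyldimethylsilyl)oxy]methyl}tetrahydrofuran-3-yl]methanol
Conditions: NaBO3·4H2O (5 equiv), THF/H2O 1:1, rt
Reagents that add atoms: sodium perborate, [Na+].[O-]OB=O
Why: Perborate oxidation of a primary alkylboronate by 1,2-migration from boron to oxygen; the mild, weakly basic oxidant should leave the silyl ether, benzyl ethers and electron-rich rings alone.

Step 12
Reactants: 22 silyl ether alcohol
Product: 23 (R)-[4-(benzyloxy)-3-methoxyphenyl][(3R,4R,5S)-5-[3,4-bis(benzyloxy)phenyl]-4-(hydroxymethyl)tetrahydrofuran-3-yl]methanol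
Conditions: TBAF (1.5 equiv), THF, 0 °C → rt; aqueous NH4Cl
Reagents that add atoms: none
Why: Fluoride desilylation; it is done while the phenols are still benzylated, so no phenoxide or catecholate is exposed to basic fluoride.

Step 13
Reactants: 23 tribenzyl diol
Product: 24 4-[(2S,3R,4R)-4-[(R)-hydroxy(4-hydroxy-3-methoxyphenyl)methyl]-3-(hydroxymethyl)tetrahydrofuran-2-yl]benzene-1,2-diol
Conditions: H2 (1 atm), 10% Pd/C, EtOAc, rt, stopped at complete debenzylation
Reagents that add atoms: none
Why: Hydrogenolysis of aryl benzyl ethers, which cleave much faster than benzylic alcohols or benzylic ring ethers under neutral conditions. A non-protic, acid-free solvent avoids solvolysis at C7, and filtration gives the air-sensitive catechol without basic work-up.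

## Compound list

1 | 3,4-bis(benzyloxy)benzaldehyde | O=Cc1ccc(OCc2ccccc2)c(OCc2ccccc2)c1 | starting material
2 | ethynyltrimethylsilane | C#C[Si](C)(C)C | starting material
3 | (R)-1-[3,4-bis(benzyloxy)phenyl]-3-(trimethylsilyl)prop-2-yn-1-ol | O[C@@H](C#C[Si](C)(C)C)c1ccc(OCc2ccccc2)c(OCc2ccccc2)c1 | intermediate (not isolated)
4 | (S)-1-[3,4-bis(benzyloxy)phenyl]prop-2-yn-1-ol | O[C@@H](C#C)c1ccc(OCc2ccccc2)c(OCc2ccccc2)c1 | intermediate
5 | methyl acrylate | C=CC(=O)OC | starting material
6 | methyl 3-{[(1S)-1-[3,4-bis(benzyloxy)phenyl]prop-2-yn-1-yl]oxy}propanoate | COC(=O)CCO[C@@H](C#C)c1ccc(OCc2ccccc2)c(OCc2ccccc2)c1 | intermediate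
7 | 3-{[(1S)-1-[3,4-bis(benzyloxy)phenyl]prop-2-yn-1-yl]oxy}propanoic acid | OC(=O)CCO[C@@H](C#C)c1ccc(OCc2ccccc2)c(OCc2ccccc2)c1 | intermediate
8 | (R)-4-benzyloxazolidin-2-one | O=C1N[C@H](Cc2ccccc2)CO1 | starting material
9 | 3-{[(1S)-1-[3,4-bis(benzyloxy)phenyl]prop-2-yn-1-yl]oxy}propanoic pivalic anhydride | CC(C)(C)C(=O)OC(=O)CCO[C@@H](C#C)c1ccc(OCc2ccccc2)c(OCc2ccccc2)c1 | intermediate (not isolated)
10 | (4R)-4-benzyl-3-(3-{[(1S)-1-[3,4-bis(benzyloxy)phenyl]prop-2-yn-1-yl]oxy}propanoyl)oxazolidin-2-one | O=C1OC[C@@H](Cc2ccccc2)N1C(=O)CCO[C@@H](C#C)c1ccc(OCc2ccccc2)c(OCc2ccccc2)c1 | intermediate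
11 | 4-(benzyloxy)-3-methoxybenzaldehyde | COc1cc(C=O)ccc1OCc1ccccc1 | starting material
12 | dibutylboron (Z)-enolate of 10 (enolate oxygen and CH2O group cis) | CCCCB(CCCC)O/C(=C\CO[C@@H](C#C)c1ccc(OCc2ccccc2)c(OCc2ccccc2)c1)N1C(=O)OC[C@H]1Cc1ccccc1 | intermediate (not isolated)
13 | dibutylboron aldolate of 14 (boron on the C7 oxygen) | COc1cc([C@H](OB(CCCC)CCCC)[C@H](C(=O)N2C(=O)OC[C@H]2Cc2ccccc2)CO[C@@H](C#C)c2ccc(OCc3ccccc3)c(OCc3ccccc3)c2)ccc1OCc1ccccc1 | intermediate (not isolated)
14 | (4R)-4-benzyl-3-[(2R,3R)-3-[4-(benzyloxy)-3-methoxyphenyl]-2-({[(1S)-1-[3,4-bis(benzyloxy)phenyl]prop-2-yn-1-yl]oxy}methyl)-3-hydroxypropanoyl]oxazolidin-2-one | COc1cc([C@H](O)[C@H](C(=O)N2C(=O)OC[C@H]2Cc2ccccc2)CO[C@@H](C#C)c2ccc(OCc3ccccc3)c(OCc3ccccc3)c2)ccc1OCc1ccccc1 | intermediate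
15 | (4R)-4-benzyl-3-[(2R,3R)-3-[4-(benzyloxy)-3-methoxyphenyl]-2-({[(1S)-1-[3,4-bis(benzyloxy)phenyl]prop-2-yn-1-yl]oxy}methyl)-3-[(tert-butyldimethylsilyl)oxy]propanoyl]oxazolidin-2-one | COc1cc([C@H](O[Si](C)(C)C(C)(C)C)[C@H](C(=O)N2C(=O)OC[C@H]2Cc2ccccc2)CO[C@@H](C#C)c2ccc(OCc3ccccc3)c(OCc3ccccc3)c2)ccc1OCc1ccccc1 | intermediate
16 | (2R,3R)-3-[4-(benzyloxy)-3-methoxyphenyl]-2-({[(1S)-1-[3,4-bis(benzyloxy)phenyl]prop-2-yn-1-yl]oxy}methyl)-3-[(tert-butyldimethylsilyl)oxy]propaneperoxoic acid | COc1cc([C@H](O[Si](C)(C)C(C)(C)C)[C@H](C(=O)OO)CO[C@@H](C#C)c2ccc(OCc3ccccc3)c(OCc3ccccc3)c2)ccc1OCc1ccccc1 | intermediate (not isolated)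
17 | (2R,3R)-3-[4-(benzyloxy)-3-methoxyphenyl]-2-({[(1S)-1-[3,4-bis(benzyloxy)phenyl]prop-2-yn-1-yl]oxy}methyl)-3-[(tert-butyldimethylsilyl)oxy]propanoic acid | COc1cc([C@H](O[Si](C)(C)C(C)(C)C)[C@H](C(=O)O)CO[C@@H](C#C)c2ccc(OCc3ccccc3)c(OCc3ccccc3)c2)ccc1OCc1ccccc1 | intermediate
18 | 1,3-dioxoisoindolin-2-yl ester of 17 | COc1cc([C@H](O[Si](C)(C)C(C)(C)C)[C@H](C(=O)ON2C(=O)c3ccccc3C2=O)CO[C@@H](C#C)c2ccc(OCc3ccccc3)c(OCc3ccccc3)c2)ccc1OCc1ccccc1 | intermediate
19 | pinacolborane | CC1(C)OBOC1(C)C | starting material
20 | 1,3-dioxoisoindolin-2-yl (2R,3R)-3-[4-(benzyloxy)-3-methoxyphenyl]-2-({[(1S,2E)-1-[3,4-bis(benzyloxy)phenyl]-3-(4,4,5,5-tetramethyl-1,3,2-dioxaborolan-2-yl)prop-2-en-1-yl]oxy}methyl)-3-[(tert-butyldimethylsilyl)oxy]propanoate | COc1cc([C@H](O[Si](C)(C)C(C)(C)C)[C@H](C(=O)ON2C(=O)c3ccccc3C2=O)CO[C@@H](/C=C/B2OC(C)(C)C(C)(C)O2)c2ccc(OCc3ccccc3)c(OCc3ccccc3)c2)ccc1OCc1ccccc1 | intermediate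
21 | (2S,3S,4R)-2-[3,4-bis(benzyloxy)phenyl]-4-{(R)-[4-(benzyloxy)-3-methoxyphenyl][(tert-butyldimethylsilyl)oxy]methyl}-3-[(4,4,5,5-tetramethyl-1,3,2-dioxaborolan-2-yl)methyl]tetrahydrofuran | COc1cc([C@H](O[Si](C)(C)C(C)(C)C)[C@H]2CO[C@H](c3ccc(OCc4ccccc4)c(OCc4ccccc4)c3)[C@H]2CB2OC(C)(C)C(C)(C)O2)ccc1OCc1ccccc1 | intermediate
22 | [(2S,3R,4R)-2-[3,4-bis(benzyloxy)phenyl]-4-{(R)-[4-(benzyloxy)-3-methoxyphenyl][(tert-butyldimethylsilyl)oxy]methyl}tetrahydrofuran-3-yl]methanol | COc1cc([C@H](O[Si](C)(C)C(C)(C)C)[C@H]2CO[C@H](c3ccc(OCc4ccccc4)c(OCc4ccccc4)c3)[C@H]2CO)ccc1OCc1ccccc1 | intermediate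
23 | (R)-[4-(benzyloxy)-3-methoxyphenyl][(3R,4R,5S)-5-[3,4-bis(benzyloxy)phenyl]-4-(hydroxymethyl)tetrahydrofuran-3-yl]methanol | COc1cc([C@H](O)[C@H]2CO[C@H](c3ccc(OCc4ccccc4)c(OCc4ccccc4)c3)[C@H]2CO)ccc1OCc1ccccc1 | intermediate
24 | 4-[(2S,3R,4R)-4-[(R)-hydroxy(4-hydroxy-3-methoxyphenyl)methyl]-3-(hydroxymethyl)tetrahydrofuran-2-yl]benzene-1,2-diol | COc1cc([C@H](O)[C@H]2CO[C@H](c3ccc(O)c(O)c3)[C@H]2CO)ccc1O | target

## Step count and least certain steps

Total: 13 steps. Longest linear sequence: 13 steps, from 1 to 24; 2, 5, 8, 11 and 19 each enter in a single step.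

**Step 10 (key step).** The most likely failure is insufficient preference for the chair that places the bulky C7 arm cis to the C9' arm, so that the 3,4-trans ring isomer competes; the stereocentre at C7 may reinforce or oppose that chair. Hydrogen transfer to the C8 radical before closure, or base-induced β-elimination of the active ester, would lower conversion. The fallback sets out from 18 and returns at 22. The same photoreductive decarboxylation applied to the alkynyl ester would close the C8 radical 5-exo-dig, where the chair only has to place the C7' aryl and the C8 arm trans, giving the 2,4-trans 2-[3,4-bis(benzyloxy)phenyl]-4-{(R)-[4-(benzyloxy)-3-methoxyphenyl][(tert-butyldimethylsilyl)oxy]methyl}-3-methylidenetetrahydrofuran F1. Hydroboration of the exocyclic alkene with 9-BBN from the face away from the larger C8 arm, then NaBO3, would put hydrogen on C8' from the aryl face and the hydroxymethyl group cis to the arm. C8' would then be set by reagent approach instead of by the radical transition state.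

**Step 9.** The risk is hydride transfer from the borane catalyst to the activated ester or the imide carbonyls, with loss of the redox-active ester while the alkyne is hydroborated. The fallback sets out from 17 and returns at 20. The acid would be masked as its tert-butyldimethylsilyl ester F2 (TBSCl, imidazole, DMF) and hydroborated with 19 under the same catalysis to the E alkenylboronate silyl ester F3. The silyl ester alone would be hydrolysed (K2CO3, MeOH/THF/H2O, 0 °C) to the alkenylboronate acid F4, which would be coupled with N-hydroxyphthalimide and DIC. The active ester would then never meet a borane, and the C–B bond would never meet peroxide.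

**Step 13.** The risk is hydrogenolysis of the p-oxygenated benzylic C7–OH bond, or of the ring C7'–O1 bond, alongside debenzylation. The fallback sets out from 22 and returns at 24. Hydrogenolysis (H2, Pd/C, EtOAc) would be run while C7 still carries its bulky silyl ether, which disfavours adsorption and cleavage at that carbon, to give the C7 O-silylated tetraol F5. The silyl group would then be removed under argon with TBAF buffered by acetic acid.

**Step 1.** The risk is poor enantioface discrimination with a slowly reacting, electron-rich aldehyde, so that uncatalysed alkynyl transfer erodes the purity of C7'. The fallback sets out from 1 and returns at 4. Ethynylmagnesium bromide (THF, 0 °C) would give racemic 1-[3,4-bis(benzyloxy)phenyl]prop-2-yn-1-ol F6. Kinetic resolution with immobilised Candida antarctica lipase B and vinyl acetate should, by the usual size rule for secondary alcohols, acylate the R enantiomer to (R)-1-[3,4-bis(benzyloxy)phenyl]prop-2-yn-1-yl acetate F7 and leave 4, which is separated by chromatography.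

## Further compounds

F1 | step 10 | 2-[3,4-bis(benzyloxy)phenyl]-4-{(R)-[4-(benzyloxy)-3-methoxyphenyl][(tert-butyldimethylsilyl)oxy]methyl}-3-methylidenetetrahydrofuran (2,4-trans, C7' and C8 as in 21) | COc1cc([C@H](O[Si](C)(C)C(C)(C)C)[C@H]2CO[C@H](c3ccc(OCc4ccccc4)c(OCc4ccccc4)c3)C2=C)ccc1OCc1ccccc1
F2 | step 9 | tert-butyldimethylsilyl ester of 17 | COc1cc([C@H](O[Si](C)(C)C(C)(C)C)[C@H](C(=O)O[Si](C)(C)C(C)(C)C)CO[C@@H](C#C)c2ccc(OCc3ccccc3)c(OCc3ccccc3)c2)ccc1OCc1ccccc1
F3 | step 9 | tert-butyldimethylsilyl (2R,3R)-3-[4-(benzyloxy)-3-methoxyphenyl]-2-({[(1S,2E)-1-[3,4-bis(benzyloxy)phenyl]-3-(4,4,5,5-tetramethyl-1,3,2-dioxaborolan-2-yl)prop-2-en-1-yl]oxy}methyl)-3-[(tert-butyldimethylsilyl)oxy]propanoate | COc1cc([C@H](O[Si](C)(C)C(C)(C)C)[C@H](C(=O)O[Si](C)(C)C(C)(C)C)CO[C@@H](/C=C/B2OC(C)(C)C(C)(C)O2)c2ccc(OCc3ccccc3)c(OCc3ccccc3)c2)ccc1OCc1ccccc1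
F4 | step 9 | (2R,3R)-3-[4-(benzyloxy)-3-methoxyphenyl]-2-({[(1S,2E)-1-[3,4-bis(benzyloxy)phenyl]-3-(4,4,5,5-tetramethyl-1,3,2-dioxaborolan-2-yl)prop-2-en-1-yl]oxy}methyl)-3-[(tert-butyldimethylsilyl)oxy]propanoic acid | COc1cc([C@H](O[Si](C)(C)C(C)(C)C)[C@H](C(=O)O)CO[C@@H](/C=C/B2OC(C)(C)C(C)(C)O2)c2ccc(OCc3ccccc3)c(OCc3ccccc3)c2)ccc1OCc1ccccc1
F5 | step 13 | 4-[(2S,3R,4R)-4-{(R)-[(tert-butyldimethylsilyl)oxy](4-hydroxy-3-methoxyphenyl)methyl}-3-(hydroxymethyl)tetrahydrofuran-2-yl]benzene-1,2-diol | COc1cc([C@H](O[Si](C)(C)C(C)(C)C)[C@H]2CO[C@H](c3ccc(O)c(O)c3)[C@H]2CO)ccc1O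
F6 | step 1 | racemic 1-[3,4-bis(benzyloxy)phenyl]prop-2-yn-1-ol | OC(C#C)c1ccc(OCc2ccccc2)c(OCc2ccccc2)c1
F7 | step 1 | (R)-1-[3,4-bis(benzyloxy)phenyl]prop-2-yn-1-yl acetate | CC(=O)O[C@H](C#C)c1ccc(OCc2ccccc2)c(OCc2ccccc2)c1
A1 | alternative 1 | racemic 2-vinyloxirane | C=CC1CO1
A2 | alternative 1 | dimethyl 2-[3,4-bis(benzyloxy)benzylidene]malonate | COC(=O)C(=Cc1ccc(OCc2ccccc2)c(OCc2ccccc2)c1)C(=O)OC
A3 | alternative 1 | dimethyl 2-[3,4-bis(benzyloxy)phenyl]-4-vinyltetrahydrofuran-3,3-dicarboxylate (2,4-trans, C2 and C4 configured as C7' and C8 of 24) | C=C[C@H]1CO[C@H](c2ccc(OCc3ccccc3)c(OCc3ccccc3)c2)C1(C(=O)OC)C(=O)OC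
A4 | alternative 2 | (2S)-2-[3,4-bis(benzyloxy)phenyl]-2,5-dihydrofuran | O1CC=C[C@H]1c1ccc(OCc2ccccc2)c(OCc2ccccc2)c1
A5 | alternative 2 | [4-(benzyloxy)-3-methoxyphenyl]ketene | O=C=Cc1ccc(OCc2ccccc2)c(OC)c1
A6 | alternative 2 | 7-endo-[4-(benzyloxy)-3-methoxyphenyl]-4-exo-[3,4-bis(benzyloxy)phenyl]-3-oxabicyclo[3.2.0]heptan-6-one | O=C1[C@@H](c2ccc(OCc3ccccc3)c(OC)c2)[C@H]2CO[C@H](c3ccc(OCc4ccccc4)c(OCc4ccccc4)c3)[C@@H]12
A7 | alternative 2 | cis-fused 4-[4-(benzyloxy)-3-methoxyphenyl]-8-[3,4-bis(benzyloxy)phenyl]-3,7-dioxabicyclo[3.3.0]octan-2-one | O=C1O[C@@H](c2ccc(OCc3ccccc3)c(OC)c2)[C@H]2CO[C@H](c3ccc(OCc4ccccc4)c(OCc4ccccc4)c3)[C@@H]12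
A8 | alternative 3 | racemic [3,4-bis(benzyloxy)phenyl](chloro)methyl (trimethylsilyl)methyl ether | C[Si](C)(C)COC(Cl)c1ccc(OCc2ccccc2)c(OCc2ccccc2)c1
A9 | alternative 3 | (5S)-5-{[(1S,2R,5S)-2-isopropyl-5-methylcyclohexyl]oxy}furan-2(5H)-one | O=C1C=C[C@@H](O[C@H]2C[C@@H](C)CC[C@@H]2C(C)C)O1
A10 | alternative 3 | 8-exo-[3,4-bis(benzyloxy)phenyl]-4-{[(1S,2R,5S)-2-isopropyl-5-methylcyclohexyl]oxy}-3,7-dioxabicyclo[3.3.0]octan-2-one | O=C1O[C@H](O[C@H]2C[C@@H](C)CC[C@@H]2C(C)C)[C@H]2CO[C@H](c3ccc(OCc4ccccc4)c(OCc4ccccc4)c3)[C@@H]12
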